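**Retrosynthetic overview**
- Last bond: C8–CH2, by Negishi coupling of an (S)-8-iodoflavanone with a chiral homoallylic alkylzinc; then one acid step removes all protecting groups.
- Side chain: the stereocentre and its bond to the CH2CH2 unit come from a copper-catalysed enantioselective SN2′ allylation of a zinc ester homoenolate on (E)-1,4-dibromo-2-methylbut-2-ene; the ester then becomes CMe2OH.
- Flavanone: Claisen–Schmidt chalcone, then catalytic asymmetric oxa-Michael closure sets C2.
- Regiochemistry of ring A: mono-MOM protection of 2′,6′-dihydroxy-4′-methoxyacetophenone, then iodination ortho to the remaining OH, fixes which oxygen becomes O1 and where C8 is.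
- Ring order: rings A and B are bought aromatics; ring C is closed before the side chain is attached.

Assumption: (E)-1,4-dibromo-2-methylbut-2-ene is used as the geometrically pure catalogue compound, and the hand of the two chiral catalysts (steps 5 and 6) is confirmed on the first run.

**Route**

Step 1
Reactants: 1 2′,6′-dihydroxy-4′-methoxyacetophenone
Product: 2 1-[2-hydroxy-4-methoxy-6-(methoxymethoxy)phenyl]ethan-1-one
Conditions: MOMCl (1.1 equiv), i-Pr2NEt, CH2Cl2, 0 °C → rt
Reagents that add atoms: chloromethyl methyl ether, COCCl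
Why: O-alkylation (MOM protection) stops after one phenol because the second OH is held in the hydrogen bond to the ketone, which marks it as the future ring oxygen O1.

Step 2
Reactants: 2 1-[2-hydroxy-4-methoxy-6-(methoxymethoxy)phenyl]ethan-1-one
Product: 3 1-[2-hydroxy-3-iodo-4-methoxy-6-(methoxymethoxy)phenyl]ethan-1-one
Conditions: BnMe3N·ICl2 (1.05 equiv), CaCO3, CH2Cl2/MeOH, rt
Reagents that add atoms: benzyltrimethylammonium dichloroiodate, C[N+](C)(C)Cc1ccccc1.Cl[I-]Cl
Why: Electrophilic aromatic iodination goes ortho to the free chelated phenol (the less hindered of the two open positions, the usual outcome for 2-hydroxy-4,6-dialkoxyacetophenones), placing iodine at the future C8.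

Step 3
Reactants: 4 2,4-dihydroxybenzaldehyde
Product: 5 2,4-bis(methoxymethoxy)benzaldehyde
Conditions: MOMCl (2.6 equiv), K2CO3, acetone, reflux
Reagents that add atoms: chloromethyl methyl ether, COCCl
Why: Twofold Williamson-type MOM protection gives a base-stable ring B aldehyde whose ortho oxygen cannot interfere in the later ring closure.

Step 4
Reactants: 3 1-[2-hydroxy-3-iodo-4-methoxy-6-(methoxymethoxy)phenyl]ethan-1-one; 5 2,4-bis(methoxymethoxy)benzaldehyde
Product: 6 (E)-3-[2,4-bis(methoxymethoxy)phenyl]-1-[2-hydroxy-3-iodo-4-methoxy-6-(methoxymethoxy)phenyl]prop-2-en-1-one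
Conditions: KOH, EtOH/H2O, 0 °C → rt
Reagents that add atoms: none
Why: Claisen–Schmidt aldol condensation gives the E-chalcone, with MOM ethers and the aryl iodide inert to hydroxide and the phenoxide form holding the chalcone open until work-up.

Step 5
Reactants: 6 (E)-3-[2,4-bis(methoxymethoxy)phenyl]-1-[2-hydroxy-3-iodo-4-methoxy-6-(methoxymethoxy)phenyl]prop-2-en-1-one
Product: 7 (2S)-2-[2,4-bis(methoxymethoxy)phenyl]-8-iodo-7-methoxy-5-(methoxymethoxy)-2,3-dihydro-4H-chromen-4-one
Conditions: quinidine- or quinine-derived 3,5-bis(trifluoromethyl)phenyl thiourea (10 mol %; whichever leads to the 2S flavanone), PhCl, 0 °C → rt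
Reagents that add atoms: none
Why: Bifunctional thiourea/amine-catalysed intramolecular oxa-Michael addition (biomimetic chalcone-to-flavanone closure) lets only the free, acidic 2′-OH add, ion-paired to the quinuclidine while the thiourea binds the enone, so that ring C closes on the face giving 2S (any 2R share becomes a separable diastereomer after step 8).

Step 6
Reactants: 8 (E)-1,4-dibromo-2-methylbut-2-ene; 9 1-ethoxy-1-(trimethylsilyloxy)cyclopropane
Product: 11 ethyl (4S)-4-(bromomethyl)-5-methylhex-5-enoate, via bis(3-ethoxy-3-oxopropyl)zinc 10 (not isolated)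
Conditions: 9 (2.4 equiv), ZnCl2 (1.2 equiv), Et2O, rt; then 8, CuBr·SMe2 (5 mol %), BINOL/bis(1-phenylethyl)amine phosphoramidite (6 mol %; all-like diastereomer, as the enantiomer that gives 4S), THF, −30 → 0 °C
Reagents that add atoms: zinc dichloride, Cl[Zn]Cl (zinc of 10 only)
Why: Proposed new method: the zinc ester homoenolate (ester β-carbon as nucleophile, from ZnCl2 ring opening of 9) transmetalates to phosphoramidite-bound copper, which attacks anti-SN2′ at C3 of 8 (the other γ-carbon, C2, is fully substituted) and expels the C1 bromide, so that reductive elimination from the ligand-bound σ-allyl trivalent copper species sets the new centre as S and leaves a non-allylic CH2Br; the closest known reactions are the racemic copper-catalysed SN2′ allylation of this zinc homoenolate and copper–phosphoramidite asymmetric allylic alkylation of 1,4-dihalobut-2-enes with Grignard or dialkylzinc reagents.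

Step 7
Reactants: 11 ethyl (4S)-4-(bromomethyl)-5-methylhex-5-enoate
Product: 13 {[(5S)-5-(bromomethyl)-2,6-dimethylhept-6-en-2-yl]oxy}trimethylsilane, via lithium tertiary alkoxide 12 (not isolated)
Conditions: MeLi (2.2 equiv), Et2O, −78 °C; then TMSCl (3 equiv), −78 °C → rt
Reagents that add atoms: methyllithium, [Li]C; chlorotrimethylsilane, C[Si](C)(C)Cl
Why: Double addition of MeLi to the ester gives the tertiary alkoxide (the primary bromide is inert at −78 °C), which is silylated in the same flask before it can close onto CH2Br, so the later organozinc carries no OH and the stereocentre is untouched.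

Step 8
Reactants: 13 {[(5S)-5-(bromomethyl)-2,6-dimethylhept-6-en-2-yl]oxy}trimethylsilane; 7 (2S)-2-[2,4-bis(methoxymethoxy)phenyl]-8-iodo-7-methoxy-5-(methoxymethoxy)-2,3-dihydro-4H-chromen-4-one
Product: 15 (2S)-2-[2,4-bis(methoxymethoxy)phenyl]-7-methoxy-5-(methoxymethoxy)-8-{(2R)-5-methyl-2-(prop-1-en-2-yl)-5-[(trimethylsilyl)oxy]hexyl}-2,3-dihydro-4H-chromen-4-one, via alkylzinc bromide 14 (not isolated)
Conditions: 13 (1.5 equiv), Zn dust, LiCl, THF, 50 °C; then 7, Pd(OAc)2 (4 mol %), CPhos (8 mol %), THF, rt → 40 °C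
Reagents that add atoms: zinc, [Zn] (zinc of 14 only)
Why: Negishi sp3–sp2 cross-coupling after LiCl-assisted zinc insertion into the primary bromide runs under neutral conditions that spare the ketone and C2, and the bulky biarylphosphine makes reductive elimination faster than β-hydride elimination, so the β-stereocentre is kept (its descriptor changes from S to R only through CIP priorities).

Step 9
Reactants: 15 (2S)-2-[2,4-bis(methoxymethoxy)phenyl]-7-methoxy-5-(methoxymethoxy)-8-{(2R)-5-methyl-2-(prop-1-en-2-yl)-5-[(trimethylsilyl)oxy]hexyl}-2,3-dihydro-4H-chromen-4-one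
Product: 16 (2S)-2-(2,4-dihydroxyphenyl)-5-hydroxy-8-[(2R)-5-hydroxy-5-methyl-2-(prop-1-en-2-yl)hexyl]-7-methoxy-2,3-dihydro-4H-chromen-4-one
Conditions: HCl (1.25 M in MeOH), 0 °C → rt
Reagents that add atoms: none
Why: Acid-catalysed transacetalisation removes the three aryl MOM ethers and methanolysis removes the tertiary TMS ether in one operation, using dilute acid instead of base to avoid retro-oxa-Michael racemisation at C2 and to leave the tertiary alcohol and isopropenyl group intact.

**Compound list**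

1 | 2′,6′-dihydroxy-4′-methoxyacetophenone | CC(=O)c1c(O)cc(OC)cc1O | starting material
2 | 1-[2-hydroxy-4-methoxy-6-(methoxymethoxy)phenyl]ethan-1-one | CC(=O)c1c(O)cc(OC)cc1OCOC | intermediate
3 | 1-[2-hydroxy-3-iodo-4-methoxy-6-(methoxymethoxy)phenyl]ethan-1-one | CC(=O)c1c(O)c(I)c(OC)cc1OCOC | intermediate
4 | 2,4-dihydroxybenzaldehyde | O=Cc1ccc(O)cc1O | starting material
5 | 2,4-bis(methoxymethoxy)benzaldehyde | O=Cc1ccc(OCOC)cc1OCOC | intermediate
6 | (E)-3-[2,4-bis(methoxymethoxy)phenyl]-1-[2-hydroxy-3-iodo-4-methoxy-6-(methoxymethoxy)phenyl]prop-2-en-1-one | O=C(/C=C/c1ccc(OCOC)cc1OCOC)c1c(O)c(I)c(OC)cc1OCOC | intermediate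
7 | (2S)-2-[2,4-bis(methoxymethoxy)phenyl]-8-iodo-7-methoxy-5-(methoxymethoxy)-2,3-dihydro-4H-chromen-4-one | Ic1c(OC)cc(OCOC)c2c1O[C@H](c1ccc(OCOC)cc1OCOC)CC2=O | intermediate
8 | (E)-1,4-dibromo-2-methylbut-2-ene | BrC/C(C)=C/CBr | starting material
9 | 1-ethoxy-1-(trimethylsilyloxy)cyclopropane | CCOC1(O[Si](C)(C)C)CC1 | starting material
10 | bis(3-ethoxy-3-oxopropyl)zinc | CCOC(=O)CC[Zn]CCC(=O)OCC | intermediate
11 | ethyl (4S)-4-(bromomethyl)-5-methylhex-5-enoate | C=C(C)[C@H](CCC(=O)OCC)CBr | intermediate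
12 | lithium (5S)-5-(bromomethyl)-2,6-dimethylhept-6-en-2-olate | [Li+].C=C(C)[C@H](CCC(C)(C)[O-])CBr | intermediate
13 | {[(5S)-5-(bromomethyl)-2,6-dimethylhept-6-en-2-yl]oxy}trimethylsilane | C=C(C)[C@H](CCC(C)(C)O[Si](C)(C)C)CBr | intermediate
14 | {(2S)-5-methyl-2-(prop-1-en-2-yl)-5-[(trimethylsilyl)oxy]hexyl}zinc bromide | C=C(C)[C@H](CCC(C)(C)O[Si](C)(C)C)C[Zn]Br | intermediate
15 | (2S)-2-[2,4-bis(methoxymethoxy)phenyl]-7-methoxy-5-(methoxymethoxy)-8-{(2R)-5-methyl-2-(prop-1-en-2-yl)-5-[(trimethylsilyl)oxy]hexyl}-2,3-dihydro-4H-chromen-4-one | C=C(C)[C@H](CCC(C)(C)O[Si](C)(C)C)Cc1c(OC)cc(OCOC)c2c1O[C@H](c1ccc(OCOC)cc1OCOC)CC2=O | intermediate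
16 | (2S)-2-(2,4-dihydroxyphenyl)-5-hydroxy-8-[(2R)-5-hydroxy-5-methyl-2-(prop-1-en-2-yl)hexyl]-7-methoxy-2,3-dihydro-4H-chromen-4-one | C=C(C)[C@H](CCC(C)(C)O)Cc1c(OC)cc(O)c2c1O[C@H](c1ccc(O)cc1O)CC2=O | target

**Step count**

Total steps: 9. Longest linear sequence: 6 (steps 1, 2, 4, 5, 8, 9).

**Steps most likely to fail, with fallbacks**

Step 6. The internally chelated zinc homoenolate may transmetalate slowly to a chiral copper centre, SN2 substitution or 1,4-debromination may compete, and the enantioselectivity is untested. The fallback sets out from 8 and uses a masked ketone homoenolate in Grignard form, the nucleophile class for which copper–phosphoramidite SN2′ substitution of 1,4-dihalobut-2-enes is established. 2-(2-Bromoethyl)-2-methyl-1,3-dioxolane and Mg give [2-(2-methyl-1,3-dioxolan-2-yl)ethyl]magnesium bromide F1. With 8, CuBr·SMe2 and the phosphoramidite (the enantiomer that delivers 3S) in CH2Cl2 at −78 °C, this gives 2-[(3S)-3-(bromomethyl)-4-methylpent-4-en-1-yl]-2-methyl-1,3-dioxolane F2. PPTS in wet acetone unmasks (5S)-5-(bromomethyl)-6-methylhept-6-en-2-one F3. One equivalent of MeLi followed by TMSCl passes through 12 and comes back to the route at 13, at a cost of two extra steps.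

Step 8. The aryl iodide is flanked by two ortho oxygens, the alkylzinc is β-branched with an allylic β-hydrogen, and zinc salts could reopen ring C. The fallback sets out from 13 and 3 and makes the aryl–CH2 bond with boron before ring C exists. CuI/PPh3-catalysed borylation of 13 with B2pin2 and LiOMe gives 4,4,5,5-tetramethyl-2-{(2S)-5-methyl-2-(prop-1-en-2-yl)-5-[(trimethylsilyl)oxy]hexyl}-1,3,2-dioxaborolane F4. B-alkyl Suzuki–Miyaura coupling with 3 (Pd(OAc)2, RuPhos, K3PO4, toluene/H2O, 80 °C, tolerated by the base-stable acetophenone) gives 1-[2-hydroxy-4-methoxy-6-(methoxymethoxy)-3-{(2R)-5-methyl-2-(prop-1-en-2-yl)-5-[(trimethylsilyl)oxy]hexyl}phenyl]ethan-1-one F5. Claisen–Schmidt condensation with 5 (KOH, EtOH, with loss of the TMS ether) gives (E)-3-[2,4-bis(methoxymethoxy)phenyl]-1-{2-hydroxy-3-[(2R)-5-hydroxy-5-methyl-2-(prop-1-en-2-yl)hexyl]-4-methoxy-6-(methoxymethoxy)phenyl}prop-2-en-1-one F6. The thiourea-catalysed closure of step 5 gives (2S)-2-[2,4-bis(methoxymethoxy)phenyl]-8-[(2R)-5-hydroxy-5-methyl-2-(prop-1-en-2-yl)hexyl]-7-methoxy-5-(methoxymethoxy)-2,3-dihydro-4H-chromen-4-one F7. Methanolic HCl as in step 9 then comes back to the route at 16.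

Step 5. Organocatalytic closure of a chalcone without an activating α-substituent may give insufficient ee, and the reaction is reversible. The fallback sets out from 6 and closes ring C without induction (NaOAc, EtOH, reflux) to give rac-2-[2,4-bis(methoxymethoxy)phenyl]-8-iodo-7-methoxy-5-(methoxymethoxy)-2,3-dihydro-4H-chromen-4-one F8. Kinetic resolution by asymmetric transfer hydrogenation ([Cp*RhCl((R,R)-TsDPEN)], HCO2H/Et3N, EtOAc, rt, stopped near half conversion) then reduces the 2R ketone to (2R,4R)-2-[2,4-bis(methoxymethoxy)phenyl]-8-iodo-7-methoxy-5-(methoxymethoxy)-3,4-dihydro-2H-chromen-4-ol F9. The unreacted (S)-ketone is recovered and comes back to the route at 7, with a ceiling of 50 % yield.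

**Further compounds**

F1 | step 6 | [2-(2-methyl-1,3-dioxolan-2-yl)ethyl]magnesium bromide | CC1(CC[Mg]Br)OCCO1
F2 | step 6 | 2-[(3S)-3-(bromomethyl)-4-methylpent-4-en-1-yl]-2-methyl-1,3-dioxolane | C=C(C)[C@H](CCC1(C)OCCO1)CBr
F3 | step 6 | (5S)-5-(bromomethyl)-6-methylhept-6-en-2-one | C=C(C)[C@H](CCC(C)=O)CBr
F4 | step 8 | 4,4,5,5-tetramethyl-2-{(2S)-5-methyl-2-(prop-1-en-2-yl)-5-[(trimethylsilyl)oxy]hexyl}-1,3,2-dioxaborolane | C=C(C)[C@H](CCC(C)(C)O[Si](C)(C)C)CB1OC(C)(C)C(C)(C)O1
F5 | step 8 | 1-[2-hydroxy-4-methoxy-6-(methoxymethoxy)-3-{(2R)-5-methyl-2-(prop-1-en-2-yl)-5-[(trimethylsilyl)oxy]hexyl}phenyl]ethan-1-one | C=C(C)[C@H](CCC(C)(C)O[Si](C)(C)C)Cc1c(OC)cc(OCOC)c(C(C)=O)c1O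
F6 | step 8 | (E)-3-[2,4-bis(methoxymethoxy)phenyl]-1-{2-hydroxy-3-[(2R)-5-hydroxy-5-methyl-2-(prop-1-en-2-yl)hexyl]-4-methoxy-6-(methoxymethoxy)phenyl}prop-2-en-1-one | C=C(C)[C@H](CCC(C)(C)O)Cc1c(OC)cc(OCOC)c(C(=O)/C=C/c2ccc(OCOC)cc2OCOC)c1O
F7 | step 8 | (2S)-2-[2,4-bis(methoxymethoxy)phenyl]-8-[(2R)-5-hydroxy-5-methyl-2-(prop-1-en-2-yl)hexyl]-7-methoxy-5-(methoxymethoxy)-2,3-dihydro-4H-chromen-4-one | C=C(C)[C@H](CCC(C)(C)O)Cc1c(OC)cc(OCOC)c2c1O[C@H](c1ccc(OCOC)cc1OCOC)CC2=O
F8 | step 5 | rac-2-[2,4-bis(methoxymethoxy)phenyl]-8-iodo-7-methoxy-5-(methoxymethoxy)-2,3-dihydro-4H-chromen-4-one | Ic1c(OC)cc(OCOC)c2c1OC(c1ccc(OCOC)cc1OCOC)CC2=O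
F9 | step 5 | (2R,4R)-2-[2,4-bis(methoxymethoxy)phenyl]-8-iodo-7-methoxy-5-(methoxymethoxy)-3,4-dihydro-2H-chromen-4-ol | Ic1c(OC)cc(OCOC)c2c1O[C@@H](c1ccc(OCOC)cc1OCOC)C[C@H]2O
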